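## The problem

Numbering used throughout: the terpenoid half carries caryophyllane numbers (C1 and C9 are the cyclobutane ring-fusion CH groups, C11 the CMe2 carbon on C1, C10 the ring CH2 on C9, C8 the methylene-bearing carbon, C4 the O- and methyl-bearing carbon, C5 the adjacent CH). Rings A, B and C are the triquinane (A the cyclopentenone, C the carboxyl ring), ring D the dihydropyran, ring E the nine-membered ring and ring F the cyclobutane.

The target is a hexacycle in which a linear cis-anti-cis triquinane is joined through a 2-alkoxy-cyclopentenone (ring A) to a dihydropyran that is cis-fused (C4 methyl and C5 hydrogen cis) to a nine-membered ring carrying a trans-fused gem-dimethylcyclobutane. Its nine stereocentres fall into two clusters, four in the terpenoid half (1S,4S,5S,9R) and five in the triquinane, separated by the flat enone, so neither half can direct the other. Within the terpenoid half, C4 and C5 lie three bonds away from the cyclobutane in any open-chain precursor and need reagent control; within the triquinane, the ring B–C fusion can direct the quaternary methyl carbon and the CH next to the ketone. The quaternary carbon of ring C has its carboxyl group on the convex face, which is the face an alkylating agent would choose, so methylation of an ester enolate would give the wrong epimer. The exocyclic methylene on the strained medium ring, the tertiary-alkyl enol ether and the epimerisable centres α to carbonyl groups will not survive strong acid or careless base. The cyclobutane has its CH2 (C10) on C9, the carbon bonded to C8, and its CMe2 (C11) on C1; this is the head-to-tail pattern of a cyclohexenone–isobutylene photoadduct, with C9 and C1 as the former α- and β-carbons and C8 as the former carbonyl carbon. The (1S,9R) pair is the mirror image of that in (−)-β-caryophyllene, so the natural terpene cannot be used and the ring must be made enantioselectively.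

## Retrosynthesis

Ring A first. Target 37 is the acid of ester 36, and 36 is opened at the bond between the ring D alkene carbon and the methyl-bearing ring B carbon to give cross-conjugated dienone 35. This Nazarov cut joins two finished, enantiopure halves at the only place where they meet. It removes the last quaternary centre and the epimerisable CH in one operation, both set by the convex face of the ring B–C bicycle. A cut through ring D instead would ask for a C–O bond to a quaternary carbon late in the synthesis.

Dienone 35 is cut at both bonds of its ketone carbon into ketene acetal triflate 22 and alkenylstannane 34, to be joined by a carbonylative coupling. This is preferred over acylation chemistry because 22 comes in one step from lactone 20, and the carbonyl carbon is then supplied by the coupling itself.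

Lactone 20 is opened at the C7–C8 bond of ring E to give 18, which carries a vinyl group on C5 and a 1-(triflyloxy)vinyl group on C9. Closing here by hydroboration and B-alkyl Suzuki coupling gives the exocyclic methylene directly. A metathesis closure would need a vinyl ketone in the presence of the lactone, and then hydrogenation and methylenation. The price is a nine-membered macrocyclisation.

Lactone 18 is cut at the C4–C5 bond and at the lactone C–O bond into methyl ketone 13 and (E)-allylboronate 16. One allylboration then makes the C–C bond, both stereocentres, the vinyl group and, after lactonisation, ring D. The forward step must distinguish the faces of a methyl alkyl ketone; that is the weak point of this cut and is covered by a longer epoxide-based detour.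

Ketone 13 goes back through 12, 11, 9 and 8 to aldehyde acid 6. One methyl nucleophile turns the acid into the C9 acetyl group and the aldehyde into the C4 carbinol, and the acetyl group is fixed as its enol triflate before the C4 ketone is unveiled. Acid 6 comes from ozonolysis of silyl enol ether 5 of ketone 4, which cuts the six-membered ring between the carbonyl carbon and its CH2 neighbour.

Ketone 4 is the C1 epimer of photoadduct 3, and 3 is cut at both new cyclobutane bonds into enone 1 and alkene 2. Only the former β-carbon has to be set in this step; the α-carbon is equilibrated twice, to cis in the bicycle for clean handling and to trans in 8 after ring opening.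

Stannane 34 comes from enol triflate 33. Its ring C quaternary centre is traced through 32, 31, 30 and 29 to the two diastereotopic esters of 28. Triflate 28 comes from Pauson–Khand enone 26, 26 from enyne 25, and 25 from malonate 23 by way of 24. The Pauson–Khand cut makes ring B, places the methyl group and the oxygen on the right carbons, and needs only one catalyst-controlled stereocentre. Boronate 16 comes from ester 14 through allylic acetate 15.

## Roads not taken

Alternative 1: The cut removes two ring bonds of the triquinane, and the forward step is a tin-hydride-mediated tandem radical cyclisation that closes rings C and A and gives A1. It builds the cis-anti-cis skeleton and the quaternary methyl carbon in one well-understood step, and in that respect it is better than a late Nazarov closure on a large substrate. Its weak points here are that A1 still carries two equal esters on ring C and has no link to the terpenoid half. Ring D would then have to be formed on a finished triquinane, with a C–O bond to the quaternary C4 and no obvious control of C4 and C5. The chosen plan sets against it a union that makes ring A and attaches ring D in two steps, with C4 and C5 fixed beforehand.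

Alternative 2: The cut is the ring E bond formed in an anionic oxy-Cope rearrangement of a bicyclic alkoxide, which expands a five-membered ring to the nine-membered ring and gives A2. This is the stronger way to make ring E: no macrocyclisation, the trans ring fusion after equilibration, and a ketone left at C8 for methylenation. A2 has a C3–C4 alkene and only C5 in place, so the oxygen at C4 would have to be added later across a medium-ring alkene, where transannular reactions and facial control are both uncertain. Its precursor also needs three stereocentres on a small bicycle. The chosen plan accepts a riskier ring closure (step 11) in return for C4 and C5 being set in an open chain and an exocyclic alkene that needs no further steps.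

Alternative 3: The cut is the ring A bond made by Lewis-acid Nazarov closure, giving A3, which is identical with 36; the precursor is dienone 35 of the present route. As a union it is fully convergent and it is used here unchanged as step 24, so in that respect the two plans are equal. Taken as the strategy, it leaves open how the terpenoid half, antipodal to the natural series, is obtained as one enantiomer, and that is decided in the photocycloaddition. The Nazarov step is at least as hard as the key step, and the chosen plan sets against that only what it adds upstream.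

Key step: step 1

Assumption: the sense of induction of the chiral catalysts in steps 1, 10 and 15 is taken by analogy with their parent substrates; in each case the antipode that gives the drawn configuration is meant.

## Route

Step 1
Reactants: 1 cyclohex-2-en-1-one; 2 2-methylprop-1-ene (isobutylene)
Product: 4 (1S,6S)-7,7-dimethylbicyclo[4.2.0]octan-2-one (cis-fused), via trans-fused photoadduct 3 (not isolated)
Conditions: B-aryl oxazaborolidine from an α,α-diarylprolinol (50 mol%) activated with AlBr3, hν (366 nm), CH2Cl2, −78 °C, excess 2; then basic Al2O3, CH2Cl2, rt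
Reagents that add atoms: none
Why: The Lewis acid bound to the carbonyl of 1 shifts the absorption to longer wavelength, so at 366 nm essentially only the complexed enone is excited. Its triplet adds to 2 stepwise through 1,4-biradicals and the cyclobutane closes by radical recombination after spin inversion, a formal [2+2] that makes the Cβ–CMe2 and Cα–CH2 bonds; the closest known reaction type is the Lewis-acid-catalysed enantioselective intermolecular enone–alkene [2+2] photocycloaddition. The head-to-tail orientation is the electronic preference of the polarised enone triplet for an electron-rich 1,1-disubstituted alkene and needs no device in the substrate. C6 (former β-carbon) is set by the catalyst, whose aryl group shields one face of the bound enone. C1 (former α-carbon) forms under kinetic control, partly as the strained trans fusion 3 that the twisted triplet allows, and is equilibrated on alumina to cis ketone 4 so that one compound is carried on. That centre is reset to trans in step 4, so the step needs only enantioface selectivity at the β-carbon and head-to-tail regioselectivity.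

Step 2
Reactants: 4 (1S,6S)-7,7-dimethylbicyclo[4.2.0]octan-2-one
Product: 5 trimethyl{[(1S,6S)-7,7-dimethylbicyclo[4.2.0]oct-2-en-2-yl]oxy}silane
Conditions: Me3SiCl, LiN(i-Pr)2 (internal quench), THF, −78 °C
Reagents that add atoms: chlorotrimethylsilane, C[Si](C)(C)Cl
Why: Kinetic deprotonation occurs at the CH2 group, because an enolate towards the ring fusion would put a double bond exocyclic to the cyclobutane; in situ silylation gives the silyl enol ether without touching the stereocentres.

Step 3
Reactants: 5 trimethyl{[(1S,6S)-7,7-dimethylbicyclo[4.2.0]oct-2-en-2-yl]oxy}silane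
Product: 6 (1S,2S)-3,3-dimethyl-2-(3-oxopropyl)cyclobutane-1-carboxylic acid
Conditions: O3, CH2Cl2/MeOH, −78 °C; Me2S, −78 °C → rt; aqueous work-up
Reagents that add atoms: ozone, [O-][O+]=O
Why: Ozonolysis of the electron-rich silyl enol ether cleaves the ring; the silyloxy carbon becomes the acid after work-up and the CH end the aldehyde after reduction with Me2S, so the two termini come out differentiated.

Step 4
Reactants: 6 (1S,2S)-3,3-dimethyl-2-(3-oxopropyl)cyclobutane-1-carboxylic acid
Product: 8 1-[(1R,2S)-2-(3-hydroxybutyl)-3,3-dimethylcyclobutyl]ethan-1-one (trans; carbinol epimers), via cis hydroxy ketone 7 (not isolated)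
Conditions: MeLi (4 equiv), Et2O, 0 °C → rt; inverse quench into cold 1 M HCl; then NaOMe, MeOH, rt
Reagents that add atoms: methyllithium, [Li]C
Why: MeLi adds to the aldehyde and converts the lithium carboxylate through its gem-diolate into the methyl ketone (acid to methyl ketone). Methoxide then equilibrates the centre α to the ketone to the trans-1,2-disubstituted cyclobutane, which avoids the cis contact of the acetyl group with the side chain and sets C9. The carbinol mixture is removed in step 7.

Step 5
Reactants: 8 1-[(1R,2S)-2-(3-hydroxybutyl)-3,3-dimethylcyclobutyl]ethan-1-one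
Product: 9 1-[(1R,2S)-3,3-dimethyl-2-{3-[(triethylsilyl)oxy]butyl}cyclobutyl]ethan-1-one
Conditions: Et3SiCl, imidazole, CH2Cl2, 0 °C
Reagents that add atoms: chlorotriethylsilane, CC[Si](Cl)(CC)CC
Why: Routine silylation of the secondary alcohol, so that the next step meets only one acidic site.

Step 6
Reactants: 9 1-[(1R,2S)-3,3-dimethyl-2-{3-[(triethylsilyl)oxy]butyl}cyclobutyl]ethan-1-one
Product: 11 1-[(1R,2S)-3,3-dimethyl-2-{3-[(triethylsilyl)oxy]butyl}cyclobutyl]ethenyl trifluoromethanesulfonate, via potassium enolate 10 (not isolated)
Conditions: KN(SiMe3)2, THF, −78 °C; then PhNTf2, −78 → 0 °C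
Reagents that add atoms: N-phenylbis(trifluoromethanesulfonimide), O=S(=O)(N(c1ccccc1)S(=O)(=O)C(F)(F)F)C(F)(F)F
Why: Kinetic deprotonation takes the methyl group (the methine would give an alkylidenecyclobutane) and O-sulfonylation gives the terminal enol triflate. C9 is now allylic and can no longer epimerise.

Step 7
Reactants: 11 1-[(1R,2S)-3,3-dimethyl-2-{3-[(triethylsilyl)oxy]butyl}cyclobutyl]ethenyl trifluoromethanesulfonate
Product: 13 1-[(1R,2S)-3,3-dimethyl-2-(3-oxobutyl)cyclobutyl]ethenyl trifluoromethanesulfonate, via free alcohol 12 (not isolated)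
Conditions: HF·pyridine, THF, 0 °C; then Dess–Martin periodinane, NaHCO3, CH2Cl2, rt
Reagents that add atoms: none
Why: Desilylation and Dess–Martin oxidation give the methyl ketone at C4; the enol triflate is inert to both reagents.

Step 8
Reactants: 14 methyl pent-4-enoate
Product: 15 methyl (E)-6-acetoxyhex-4-enoate
Conditions: (Z)-AcOCH2CH=CHCH2OAc (3 equiv), second-generation Grubbs catalyst (2 mol%), CH2Cl2, 40 °C
Reagents that add atoms: (Z)-but-2-ene-1,4-diyl diacetate, CC(=O)OC/C=C\COC(C)=O
Why: Cross-metathesis of a terminal alkene with an excess of a symmetrical internal alkene; the E isomer should predominate and residual Z isomer is corrected in step 9.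

Step 9
Reactants: 15 methyl (E)-6-acetoxyhex-4-enoate
Product: 16 methyl (E)-6-(5,5-dimethyl-1,3,2-dioxaborinan-2-yl)hex-4-enoate
Conditions: bis(neopentyl glycolato)diboron, Pd2(dba)3 (2.5 mol%), DMSO, 50 °C
Reagents that add atoms: bis(neopentyl glycolato)diboron, CC1(C)COB(OC1)B1OCC(C)(C)CO1
Why: Palladium-catalysed borylation of an allylic acetate passes through a π-allyl complex and gives the linear (E)-allylboronate whatever the geometry of 15.

Step 10
Reactants: 13 1-[(1R,2S)-3,3-dimethyl-2-(3-oxobutyl)cyclobutyl]ethenyl trifluoromethanesulfonate; 16 methyl (E)-6-(5,5-dimethyl-1,3,2-dioxaborinan-2-yl)hex-4-enoate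
Product: 18 1-[(1R,2S)-2-{2-[(2S,3R)-3-ethenyl-2-methyl-6-oxooxan-2-yl]ethyl}-3,3-dimethylcyclobutyl]ethenyl trifluoromethanesulfonate, via hydroxy ester 17 (not isolated)
Conditions: (R)-3,3′-Br2-BINOL (15 mol%), t-BuOH (2 equiv), toluene, −35 °C → rt; then pyridinium p-toluenesulfonate (cat.), toluene, 50 °C
Reagents that add atoms: none
Why: Chiral-biphenol-catalysed allylboration of a methyl ketone through a closed chair: the (E)-boronate holds its γ-substituent equatorial and the larger ketone arm sits equatorial, which puts the vinyl group and the C3 chain cis on the later lactone. The diol bound to boron selects the ketone face and so fixes C4 and C5 relative to the remote cyclobutane. Acid-catalysed lactonisation of 17 closes ring D.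

Step 11
Reactants: 18 the vinyl lactone enol triflate of step 10
Product: 20 3-[(1S,4S,5S,9R)-4-hydroxy-4,11,11-trimethyl-8-methylidenebicyclo[7.2.0]undecan-5-yl]propanoic acid δ-lactone, via B-alkyl-9-BBN 19 (not isolated)
Conditions: 9-BBN-H, THF, 0 °C → rt; then Pd(dppf)Cl2 (10 mol%), AsPh3, Cs2CO3, DMF/THF/H2O, 50 °C, slow addition to high dilution
Reagents that add atoms: none
Why: 9-BBN-H hydroborates only the monosubstituted alkene. Intramolecular B-alkyl Suzuki–Miyaura coupling with the enol triflate forms the C7–C8 bond, closes ring E (a closure known for nine-membered carbocycles) and leaves the exocyclic methylene in place. No stereocentre is formed.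

Step 12
Reactants: 20 the tricyclic δ-lactone of step 11
Product: 22 ketene acetal triflate of 20 (lactone C=O replaced by C(OSO2CF3)=CH in ring D), via potassium enolate 21 (not isolated)
Conditions: KN(SiMe3)2, THF/HMPA, −78 °C; then PhNTf2; used without chromatography
Reagents that add atoms: N-phenylbis(trifluoromethanesulfonimide), O=S(=O)(N(c1ccccc1)S(=O)(=O)C(F)(F)F)C(F)(F)F
Why: The lactone α-CH2 is the only acidic position; O-triflation of δ-lactone enolates to ketene acetal triflates is established, and the product is used at once because it is labile.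

Step 13
Reactants: 23 dimethyl propanedioate (dimethyl malonate)
Product: 24 dimethyl 2-(prop-2-en-1-yl)propanedioate
Conditions: allyl bromide, K2CO3, acetone, reflux
Reagents that add atoms: allyl bromide, C=CCBr
Why: Malonate alkylation; an excess of 23 limits dialkylation.

Step 14
Reactants: 24 dimethyl 2-(prop-2-en-1-yl)propanedioate
Product: 25 dimethyl 2-(but-2-yn-1-yl)-2-(prop-2-en-1-yl)propanedioate
Conditions: NaH, THF, 0 °C; 1-bromobut-2-yne, rt
Reagents that add atoms: 1-bromobut-2-yne, CC#CCBr
Why: Second malonate alkylation gives the 1,6-enyne.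

Step 15
Reactants: 25 dimethyl 2-(but-2-yn-1-yl)-2-(prop-2-en-1-yl)propanedioate
Product: 26 dimethyl (3aR)-6-methyl-5-oxo-3,3a,4,5-tetrahydropentalene-2,2(1H)-dicarboxylate
Conditions: [Rh(CO)2Cl]2 (3 mol%), (R)-BINAP (9 mol%), AgOTf (12 mol%), CO (1 atm), THF, 90 °C
Reagents that add atoms: carbon monoxide, [C-]#[O+]
Why: Rhodium-catalysed asymmetric Pauson–Khand reaction; the BINAP-bound metal selects the alkene face and sets the ring-fusion CH, and the alkyne methyl group ends α to the ketone, where ring B needs it.

Step 16
Reactants: 26 dimethyl (3aR)-6-methyl-5-oxo-3,3a,4,5-tetrahydropentalene-2,2(1H)-dicarboxylate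
Product: 28 dimethyl (3aR,6aR)-4-methyl-5-{[(trifluoromethyl)sulfonyl]oxy}-3,3a,6,6a-tetrahydropentalene-2,2(1H)-dicarboxylate, via triethylsilyl enol ether 27 (not isolated)
Conditions: Et3SiH, RhCl(PPh3)3 (1 mol%), benzene, 60 °C; then CsF, PhNTf2, 1,2-dimethoxyethane, rt
Reagents that add atoms: N-phenylbis(trifluoromethanesulfonimide), O=S(=O)(N(c1ccccc1)S(=O)(=O)C(F)(F)F)C(F)(F)F
Why: 1,4-Hydrosilylation delivers hydride to the ring-fusion β-carbon on the side of the existing ring-fusion hydrogen (only the cis-bicyclo[3.3.0]octane is within reach) and gives the tetrasubstituted silyl enol ether regiospecifically. Fluoride and PhNTf2 turn it into the enol triflate without enolate equilibration.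

Step 17
Reactants: 28 the enol triflate diester of step 16
Product: 29 (2R,3aR,6aR)-2-(methoxycarbonyl)-4-methyl-5-{[(trifluoromethyl)sulfonyl]oxy}-1,2,3,3a,6,6a-hexahydropentalene-2-carboxylic acid (acid on the convex face)
Conditions: Me3SnOH (1.5 equiv), 1,2-dichloroethane, 60 °C; 1 M HCl work-up
Reagents that add atoms: trimethyltin hydroxide, C[Sn](C)(C)O
Why: The ester on the convex face, cis to the ring-fusion hydrogens, is the more accessible of the two diastereotopic esters and should be cleaved first by this mild reagent; the choice sets the ring C quaternary centre.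

Step 18
Reactants: 29 the half acid of step 17
Product: 30 (2S,3aR,6aR)-2-(hydroxymethyl)-4-methyl-5-{[(trifluoromethyl)sulfonyl]oxy}-1,2,3,3a,6,6a-hexahydropentalene-2-carboxylic acid
Conditions: LiBH4, THF/MeOH, 0 °C → rt; 1 M HCl work-up
Reagents that add atoms: none
Why: LiBH4 reduces the remaining concave-face ester but not the lithium carboxylate; the enol triflate is untouched.

Step 19
Reactants: 30 the hydroxy acid of step 18
Product: 31 methyl (2S,3aR,6aR)-2-(hydroxymethyl)-4-methyl-5-{[(trifluoromethyl)sulfonyl]oxy}-1,2,3,3a,6,6a-hexahydropentalene-2-carboxylate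
Conditions: Me3SiCHN2, toluene/MeOH, 0 °C
Reagents that add atoms: (trimethylsilyl)diazomethane, C[Si](C)(C)C=[N+]=[N-]
Why: Mild methyl ester formation from the hindered acid.

Step 20
Reactants: 31 the hydroxy ester of step 19
Product: 32 methyl (2R,3aR,6aR)-2-(iodomethyl)-4-methyl-5-{[(trifluoromethyl)sulfonyl]oxy}-1,2,3,3a,6,6a-hexahydropentalene-2-carboxylate
Conditions: I2, PPh3, imidazole, toluene, 80 °C
Reagents that add atoms: iodine, II
Why: Appel-type iodination; heating is needed for the neopentyl-type alcohol.

Step 21
Reactants: 32 the iodide of step 20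
Product: 33 methyl (2S,3aR,6aR)-2,4-dimethyl-5-{[(trifluoromethyl)sulfonyl]oxy}-1,2,3,3a,6,6a-hexahydropentalene-2-carboxylate
Conditions: Bu3SnH (0.3 M), AIBN (cat.), toluene, 80 °C
Reagents that add atoms: none
Why: Radical deiodination turns the concave-face CH2I into the methyl group; a high stannane concentration should outrun transannular addition of the primary radical to the ring B alkene.

Step 22
Reactants: 33 the enol triflate of step 21
Product: 34 methyl (2S,3aR,6aR)-2,4-dimethyl-5-(trimethylstannyl)-1,2,3,3a,6,6a-hexahydropentalene-2-carboxylate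
Conditions: Me3SnSnMe3, Pd(PPh3)4 (5 mol%), LiCl, THF, 65 °C
Reagents that add atoms: hexamethylditin, C[Sn](C)(C)[Sn](C)(C)C
Why: Palladium-catalysed stannylation of an enol triflate (Stille-type coupling with the distannane).

Step 23
Reactants: 22 ketene acetal triflate of 20; 34 the alkenylstannane of step 22
Product: 35 dienone: the ketone carbon links the oxygen-bearing alkene carbon of ring D (from 22) and the stannyl-bearing alkene carbon of 34, all other groups unchanged
Conditions: CO (1 atm), Pd(PPh3)4 (5 mol%), LiCl, THF, 50 °C
Reagents that add atoms: carbon monoxide, [C-]#[O+]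
Why: Carbonylative Stille coupling (oxidative addition of the triflate, CO insertion, transmetallation from tin) joins the halves and supplies the ring A carbonyl carbon; the same coupling followed by Nazarov closure is an established way to build fused cyclopentenones.

Step 24
Reactants: 35 the dienone of step 23
Product: 36 methyl ester of the target
Conditions: Cu(OTf)2 (1 equiv), ClCH2CH2Cl, rt → 50 °C
Reagents that add atoms: none
Why: Nazarov cyclisation, a conrotatory 4π closure of the α-alkoxy pentadienyl cation. The new bond to the methyl-bearing ring B carbon forms on the convex face of the bicyclo[3.3.0]octene, anti to ring C, which gives the cis-anti-cis triquinane. The oxyallyl cation loses the proton next to its oxygen-stabilised end, and protonation α to the ketone gives the cis A–B fusion.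

Step 25
Reactants: 36 methyl ester of the target
Product: 37 the target acid, CNP0483070.2
Conditions: LiOH, THF/MeOH/H2O, 40 °C; then 1 M HCl
Reagents that add atoms: lithium hydroxide, [Li+].[OH-]
Why: Saponification of the convex-face ester; the CH α to the ketone can only relax to the cis fusion it already has.

## Compound list

1 | cyclohex-2-en-1-one | O=C1C=CCCC1 | starting material
2 | 2-methylprop-1-ene | C=C(C)C | starting material
3 | (1R,6S)-7,7-dimethylbicyclo[4.2.0]octan-2-one, trans-fused | O=C1CCC[C@H]2[C@H]1CC2(C)C | intermediate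
4 | (1S,6S)-7,7-dimethylbicyclo[4.2.0]octan-2-one, cis-fused | O=C1CCC[C@H]2[C@@H]1CC2(C)C | intermediate
5 | trimethyl{[(1S,6S)-7,7-dimethylbicyclo[4.2.0]oct-2-en-2-yl]oxy}silane | C[Si](C)(C)OC1=CCC[C@H]2[C@@H]1CC2(C)C | intermediate
6 | (1S,2S)-3,3-dimethyl-2-(3-oxopropyl)cyclobutane-1-carboxylic acid | O=CCC[C@H]1[C@@H](C(=O)O)CC1(C)C | intermediate
7 | 1-[(1S,2S)-2-(3-hydroxybutyl)-3,3-dimethylcyclobutyl]ethan-1-one | CC(O)CC[C@H]1[C@@H](C(C)=O)CC1(C)C | intermediate
8 | 1-[(1R,2S)-2-(3-hydroxybutyl)-3,3-dimethylcyclobutyl]ethan-1-one | CC(O)CC[C@H]1[C@H](C(C)=O)CC1(C)C | intermediate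
9 | 1-[(1R,2S)-3,3-dimethyl-2-{3-[(triethylsilyl)oxy]butyl}cyclobutyl]ethan-1-one | CC(O[Si](CC)(CC)CC)CC[C@H]1[C@H](C(C)=O)CC1(C)C | intermediate
10 | potassium enolate of 9 (methyl side) | [K+].CC(O[Si](CC)(CC)CC)CC[C@H]1[C@H](C(=C)[O-])CC1(C)C | intermediate
11 | 1-[(1R,2S)-3,3-dimethyl-2-{3-[(triethylsilyl)oxy]butyl}cyclobutyl]ethenyl trifluoromethanesulfonate | CC(O[Si](CC)(CC)CC)CC[C@H]1[C@H](C(=C)OS(=O)(=O)C(F)(F)F)CC1(C)C | intermediate
12 | 1-[(1R,2S)-2-(3-hydroxybutyl)-3,3-dimethylcyclobutyl]ethenyl trifluoromethanesulfonate | CC(O)CC[C@H]1[C@H](C(=C)OS(=O)(=O)C(F)(F)F)CC1(C)C | intermediate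
13 | 1-[(1R,2S)-3,3-dimethyl-2-(3-oxobutyl)cyclobutyl]ethenyl trifluoromethanesulfonate | CC(=O)CC[C@H]1[C@H](C(=C)OS(=O)(=O)C(F)(F)F)CC1(C)C | intermediate
14 | methyl pent-4-enoate | C=CCCC(=O)OC | starting material
15 | methyl (E)-6-acetoxyhex-4-enoate | COC(=O)CC/C=C/COC(C)=O | intermediate
16 | methyl (E)-6-(5,5-dimethyl-1,3,2-dioxaborinan-2-yl)hex-4-enoate | COC(=O)CC/C=C/CB1OCC(C)(C)CO1 | intermediate
17 | methyl (4R,5S)-7-[(1S,4R)-2,2-dimethyl-4-{1-[(trifluoromethylsulfonyl)oxy]ethenyl}cyclobutyl]-4-ethenyl-5-hydroxy-5-methylheptanoate | COC(=O)CC[C@H](C=C)[C@@](C)(O)CC[C@H]1[C@H](C(=C)OS(=O)(=O)C(F)(F)F)CC1(C)C | intermediate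
18 | 1-[(1R,2S)-2-{2-[(2S,3R)-3-ethenyl-2-methyl-6-oxooxan-2-yl]ethyl}-3,3-dimethylcyclobutyl]ethenyl trifluoromethanesulfonate | C=C[C@H]1CCC(=O)O[C@@]1(C)CC[C@H]1[C@H](C(=C)OS(=O)(=O)C(F)(F)F)CC1(C)C | intermediate
19 | B-alkyl-9-borabicyclo[3.3.1]nonane from anti-Markovnikov hydroboration of the vinyl group of 18 | B1(C2CCCC1CCC2)CC[C@H]1CCC(=O)O[C@@]1(C)CC[C@H]1[C@H](C(=C)OS(=O)(=O)C(F)(F)F)CC1(C)C | intermediate
20 | 3-[(1S,4S,5S,9R)-4-hydroxy-4,11,11-trimethyl-8-methylidenebicyclo[7.2.0]undecan-5-yl]propanoic acid δ-lactone | C=C1CC[C@H]2CCC(=O)O[C@@]2(C)CC[C@H]2[C@H]1CC2(C)C | intermediate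
21 | potassium enolate of lactone 20 | [K+].C=C1CC[C@H]2CC=C([O-])O[C@@]2(C)CC[C@H]2[C@H]1CC2(C)C | intermediate
22 | ketene acetal triflate of 20 | C=C1CC[C@H]2CC=C(OS(=O)(=O)C(F)(F)F)O[C@@]2(C)CC[C@H]2[C@H]1CC2(C)C | intermediate
23 | dimethyl propanedioate | COC(=O)CC(=O)OC | starting material
24 | dimethyl 2-(prop-2-en-1-yl)propanedioate | COC(=O)C(CC=C)C(=O)OC | intermediate
25 | dimethyl 2-(but-2-yn-1-yl)-2-(prop-2-en-1-yl)propanedioate | COC(=O)C(CC=C)(CC#CC)C(=O)OC | intermediate
26 | dimethyl (3aR)-6-methyl-5-oxo-3,3a,4,5-tetrahydropentalene-2,2(1H)-dicarboxylate | O=C1C[C@H]2CC(C(=O)OC)(C(=O)OC)CC2=C1C | intermediate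
27 | dimethyl (3aR,6aR)-4-methyl-5-[(triethylsilyl)oxy]-3,3a,6,6a-tetrahydropentalene-2,2(1H)-dicarboxylate | CC1=C(O[Si](CC)(CC)CC)C[C@H]2CC(C(=O)OC)(C(=O)OC)C[C@H]21 | intermediate
28 | dimethyl (3aR,6aR)-4-methyl-5-{[(trifluoromethyl)sulfonyl]oxy}-3,3a,6,6a-tetrahydropentalene-2,2(1H)-dicarboxylate | CC1=C(OS(=O)(=O)C(F)(F)F)C[C@H]2CC(C(=O)OC)(C(=O)OC)C[C@H]21 | intermediate
29 | (2R,3aR,6aR) half acid, CO2H on the convex face | CC1=C(OS(=O)(=O)C(F)(F)F)C[C@H]2C[C@](C(=O)OC)(C(=O)O)C[C@H]21 | intermediate
30 | (2S,3aR,6aR) hydroxymethyl acid | CC1=C(OS(=O)(=O)C(F)(F)F)C[C@H]2C[C@](CO)(C(=O)O)C[C@H]21 | intermediate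
31 | methyl (2S,3aR,6aR)-2-(hydroxymethyl)-4-methyl-5-(triflyloxy)-1,2,3,3a,6,6a-hexahydropentalene-2-carboxylate | CC1=C(OS(=O)(=O)C(F)(F)F)C[C@H]2C[C@](CO)(C(=O)OC)C[C@H]21 | intermediate
32 | methyl (2R,3aR,6aR)-2-(iodomethyl)-4-methyl-5-(triflyloxy)-1,2,3,3a,6,6a-hexahydropentalene-2-carboxylate | CC1=C(OS(=O)(=O)C(F)(F)F)C[C@H]2C[C@](CI)(C(=O)OC)C[C@H]21 | intermediate
33 | methyl (2S,3aR,6aR)-2,4-dimethyl-5-(triflyloxy)-1,2,3,3a,6,6a-hexahydropentalene-2-carboxylate | CC1=C(OS(=O)(=O)C(F)(F)F)C[C@H]2C[C@](C)(C(=O)OC)C[C@H]21 | intermediate
34 | methyl (2S,3aR,6aR)-2,4-dimethyl-5-(trimethylstannyl)-1,2,3,3a,6,6a-hexahydropentalene-2-carboxylate | CC1=C([Sn](C)(C)C)C[C@H]2C[C@](C)(C(=O)OC)C[C@H]21 | intermediate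
35 | cross-conjugated dienone joining ring D of 22 and the cyclopentene of 34 through a ketone | C=C1CC[C@H]2CC=C(C(=O)C3=C(C)[C@@H]4C[C@@](C)(C(=O)OC)C[C@@H]4C3)O[C@@]2(C)CC[C@H]2[C@H]1CC2(C)C | intermediate
36 | methyl ester of the target | C=C1CC[C@H]2CC3=C(O[C@@]2(C)CC[C@H]2[C@H]1CC2(C)C)C(=O)[C@@H]1C[C@H]2C[C@](C)(C(=O)OC)C[C@H]2[C@]31C | intermediate
37 | target acid CNP0483070.2 | C=C1CC[C@H]2CC3=C(O[C@@]2(C)CC[C@H]2[C@H]1CC2(C)C)C(=O)[C@@H]1C[C@H]2C[C@](C)(C(=O)O)C[C@H]2[C@]31C | target

## Step count and least certain steps

Total: 25 steps. Longest linear sequence: 13 steps (1–7, 10–12, 23–25 from cyclohexenone; the ring B–C branch, 13–22 then 23–25, is equally long).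

Step 1 (key step). Enantioface shielding may be incomplete, because free enone is also excited to some extent at 366 nm and the Lewis acid can degrade under irradiation, and some head-to-head addition may occur. Fallback: irradiate 1 and 2 without the Lewis acid and equilibrate on alumina, which gives 4 together with its mirror image (1R,6R)-7,7-dimethylbicyclo[4.2.0]octan-2-one F1. Add lithiated (S)-N,S-dimethyl-S-phenylsulfoximine, separate the diastereomeric adducts by chromatography and heat the adduct of the (1S,6S) ketone, β-hydroxysulfoximine F2, to release 4. The fallback sets out from 1 and 2 and returns at 4.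

Step 10. The catalyst may fail to tell the methyl arm from the primary alkyl arm of ketone 13, which would erode both the facial and the anti/syn selectivity; slow ligand exchange on the cyclic boronate would also let an unselective background reaction compete. Fallback: build both centres on an alkene of fixed geometry, setting out from 8 and returning at 18.
- Mask the acetyl group with ethylene glycol to give 4-[(1S,4R)-2,2-dimethyl-4-(2-methyl-1,3-dioxolan-2-yl)cyclobutyl]butan-2-ol F3, and oxidise with Dess–Martin periodinane to the corresponding butan-2-one F4.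
- Olefinate with triethyl phosphonoacetate and NaH and remove the Z isomer to obtain the ethyl (E)-3-methylpent-2-enoate F5; reduce with i-Bu2AlH to the (E)-allylic alcohol F6.
- Sharpless epoxidation (Ti(OiPr)4, L-(+)-diethyl tartrate, t-BuOOH) gives the (2S,3S)-epoxy alcohol F7.
- CuI-catalysed opening with 2-(1,3-dioxan-2-yl)ethylmagnesium bromide at the secondary epoxide carbon, with inversion, gives the 1,3-diol F8.
- TEMPO/PhI(OAc)2 gives the β-hydroxy aldehyde F9, and Cp2Ti(μ-Cl)(μ-CH2)AlMe2 gives the vinyl compound F10.
- CrO3/H2SO4 in acetone removes both acetals and oxidises the ring D lactol to the keto lactone F11.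
- Tf2O with 2,6-di-tert-butyl-4-methylpyridine forms the terminal enol triflate, which is 18.

Step 11. Intermolecular coupling (oligomers) may outrun the nine-membered closure, and the alkylpalladium intermediate may be lost to β-hydride elimination or protodeboronation. Fallback: close the ring by carbonyl addition instead, setting out from 18 and returning at 20. Hydroboration with 9-BBN-H and oxidation with NaBO3 gives the primary alcohol F12, and Dess–Martin oxidation gives the aldehyde F13. Nozaki–Hiyama–Kishi closure (CrCl2, catalytic NiCl2, DMSO, high dilution) of the enol triflate onto the aldehyde gives the nine-membered allylic alcohol F14. Its formate ester F15 is reduced with Pd(OAc)2/PBu3, which delivers hydride to the ring carbon and restores the exocyclic alkene of 20.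

Step 23. Ketene acetal triflate 22 may hydrolyse before oxidative addition, and slow transmetallation of the tetrasubstituted stannane may lead to coupling without CO or to reduction of the triflate. Fallback: avoid both 22 and CO, setting out from 20 and 33 and returning at 35. Reduce 20 with i-Bu2AlH to the lactol F16 and dehydrate with MsCl/Et3N to the dihydropyran F17, which t-BuLi lithiates at the oxygen-bearing alkene carbon. In parallel, convert 33 by palladium-catalysed aminocarbonylation (Pd(OAc)2, Ph2P(CH2)3PPh2, CO, MeNH(OMe)·HCl, Et3N) into the Weinreb amide F18. Addition of lithiated F17 to F18 gives 35.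

## Further compounds

F1 | step 1 | (1R,6R)-7,7-dimethylbicyclo[4.2.0]octan-2-one (enantiomer of 4) | O=C1CCC[C@@H]2[C@H]1CC2(C)C
F2 | step 1 | β-hydroxysulfoximine from 4 and (S)-N,S-dimethyl-S-phenylsulfoximine | CN=[S@](=O)(C[C@@]1(O)CCC[C@H]2[C@@H]1CC2(C)C)c1ccccc1
F3 | step 10 | 4-[(1S,4R)-2,2-dimethyl-4-(2-methyl-1,3-dioxolan-2-yl)cyclobutyl]butan-2-ol | CC(O)CC[C@H]1[C@H](C2(C)OCCO2)CC1(C)C
F4 | step 10 | 4-[(1S,4R)-2,2-dimethyl-4-(2-methyl-1,3-dioxolan-2-yl)cyclobutyl]butan-2-one | CC(=O)CC[C@H]1[C@H](C2(C)OCCO2)CC1(C)C
F5 | step 10 | ethyl (E)-5-[(1S,4R)-2,2-dimethyl-4-(2-methyl-1,3-dioxolan-2-yl)cyclobutyl]-3-methylpent-2-enoate | CCOC(=O)/C=C(\C)CC[C@H]1[C@H](C2(C)OCCO2)CC1(C)C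
F6 | step 10 | (E)-5-[(1S,4R)-2,2-dimethyl-4-(2-methyl-1,3-dioxolan-2-yl)cyclobutyl]-3-methylpent-2-en-1-ol | OC/C=C(\C)CC[C@H]1[C@H](C2(C)OCCO2)CC1(C)C
F7 | step 10 | (2S,3S)-epoxy alcohol of F6 | OC[C@@H]1O[C@@]1(C)CC[C@H]1[C@H](C2(C)OCCO2)CC1(C)C
F8 | step 10 | (2R,3S)-2-[2-(1,3-dioxan-2-yl)ethyl]-3-methylpentane-1,3-diol carrying the ketal cyclobutyl group at C5 | OC[C@@H](CCC1OCCCO1)[C@@](C)(O)CC[C@H]1[C@H](C2(C)OCCO2)CC1(C)C
F9 | step 10 | β-hydroxy aldehyde from oxidation of the primary alcohol of F8 | O=C[C@@H](CCC1OCCCO1)[C@@](C)(O)CC[C@H]1[C@H](C2(C)OCCO2)CC1(C)C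
F10 | step 10 | vinyl compound from methylenation of F9 | C=C[C@@H](CCC1OCCCO1)[C@@](C)(O)CC[C@H]1[C@H](C2(C)OCCO2)CC1(C)C
F11 | step 10 | keto lactone: 18 with an acetyl group in place of the enol triflate | C=C[C@H]1CCC(=O)O[C@@]1(C)CC[C@H]1[C@H](C(C)=O)CC1(C)C
F12 | step 11 | primary alcohol from hydroboration–oxidation of the vinyl group of 18 | OCC[C@H]1CCC(=O)O[C@@]1(C)CC[C@H]1[C@H](C(=C)OS(=O)(=O)C(F)(F)F)CC1(C)C
F13 | step 11 | aldehyde from oxidation of F12 | O=CC[C@H]1CCC(=O)O[C@@]1(C)CC[C@H]1[C@H](C(=C)OS(=O)(=O)C(F)(F)F)CC1(C)C
F14 | step 11 | nine-membered allylic alcohol: 20 with OH on C7 (epimers) | C=C1C(O)C[C@H]2CCC(=O)O[C@@]2(C)CC[C@H]2[C@H]1CC2(C)C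
F15 | step 11 | formate ester of F14 | C=C1C(OC=O)C[C@H]2CCC(=O)O[C@@]2(C)CC[C@H]2[C@H]1CC2(C)C
F16 | step 23 | lactol from reduction of 20 | C=C1CC[C@H]2CCC(O)O[C@@]2(C)CC[C@H]2[C@H]1CC2(C)C
F17 | step 23 | dihydropyran from dehydration of F16 | C=C1CC[C@H]2CC=CO[C@@]2(C)CC[C@H]2[C@H]1CC2(C)C
F18 | step 23 | N-methoxy-N-methyl amide from aminocarbonylation of 33 | CON(C)C(=O)C1=C(C)[C@@H]2C[C@@](C)(C(=O)OC)C[C@@H]2C1
A1 | alternative 1 | cis-anti-cis triquinane ketal diester with exocyclic methylene on ring A | C=C1CC2(OCCO2)[C@@H]3C[C@H]4CC(C(=O)OC)(C(=O)OC)C[C@H]4[C@]13C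
A2 | alternative 2 | trans-fused (E)-cyclononenone with silyloxymethyl CH centre | O=C1CC[C@@H](CO[Si](C)(C)C(C)(C)C)/C(C)=C/C[C@H]2[C@H]1CC2(C)C
A3 | alternative 3 | methyl ester of the target (identical with 36) | C=C1CC[C@H]2CC3=C(O[C@@]2(C)CC[C@H]2[C@H]1CC2(C)C)C(=O)[C@@H]1C[C@H]2C[C@](C)(C(=O)OC)C[C@H]2[C@]31C
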